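**Plan**

- Chain atoms are numbered C1 (benzylic CH2) to C15 (the CMe2 carbon of the pyranone). The retrosynthesis cuts C7–C8 first, then C1–C2 together with C3–CH3, then C4–C5. In the pyranone it cuts O–C15 and C12–C13.
- Enabling feature: the C2=C3 alkene is E-trisubstituted with its C3 methyl on the same side as C1. This is the pattern left by syn methyl–metal addition to a terminal alkyne followed by a geometry-retaining benzylation. C5 (as a carbinol) and C6≡C7 pass through that step as the second half of a skipped diyne.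
- Forward: arene 6 and diyne 12 are joined (C3–Me, C1–C2), and the remaining alkyne is turned into a (Z)-iodoalkene (17). The only ring, the dihydropyran, is closed separately by O–C15 etherification (27). Fragments 17 and 27 are united at C7–C8, both carbinols are oxidised, and the phenol is unmasked.
- Stereochemistry: C11 (R) comes from (S)-2-methylglycidol, and its C–O bond is never broken. The 2E geometry comes from the carbometalation/coupling. The 6Z geometry comes from trans-hydroalumination–iodination and a retentive Suzuki coupling.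

Key step: step 9

Remark: the carbinol carbons C5 and C12 (ring C3) are carried as mixtures of epimers because both end as ketones; (S)-2-methylglycidol is taken as a commercial, enantioenriched epoxide.

**Route**

Step 1
Reactants: 1 2-methylhydroquinone
Product: 2 2-methyl-4-(triisopropylsilyloxy)phenol
Conditions: TIPSCl (1.0 equiv), imidazole, DMF, 0 °C
Reagents that add atoms: triisopropylsilyl chloride, CC(C)[Si](Cl)(C(C)C)C(C)C
Why: O-silylation with a bulky chlorosilane should take the hydroxyl remote from the ring methyl, which is the less hindered one, and leave the ortho-methyl-flanked hydroxyl free.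

Step 2
Reactants: 2 2-methyl-4-(triisopropylsilyloxy)phenol
Product: 3 2-hydroxy-3-methyl-5-(triisopropylsilyloxy)benzaldehyde
Conditions: MgCl2, Et3N, (CH2O)n, THF, reflux
Reagents that add atoms: paraformaldehyde (as formaldehyde), C=O
Why: Casnati–Skattebøl ortho-formylation, in which the magnesium phenoxide delivers formaldehyde to the only free ortho position and a second formaldehyde oxidises the benzylic alkoxide.

Step 3
Reactants: 3 2-hydroxy-3-methyl-5-(triisopropylsilyloxy)benzaldehyde
Product: 4 2-methoxy-3-methyl-5-(triisopropylsilyloxy)benzaldehyde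
Conditions: MeI, K2CO3, acetone, 50 °C
Reagents that add atoms: iodomethane, CI
Why: Williamson O-methylation of the salicylaldehyde phenol under anhydrous carbonate conditions that an aryl triisopropylsilyl ether should tolerate.

Step 4
Reactants: 4 2-methoxy-3-methyl-5-(triisopropylsilyloxy)benzaldehyde
Product: 5 [2-methoxy-3-methyl-5-(triisopropylsilyloxy)phenyl]methanol
Conditions: NaBH4, MeOH/THF, 0 °C
Reagents that add atoms: none
Why: Borohydride reduction of an aryl aldehyde to the benzylic alcohol, with no other reducible group present.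

Step 5
Reactants: 5 [2-methoxy-3-methyl-5-(triisopropylsilyloxy)phenyl]methanol
Product: 6 2-methoxy-3-methyl-5-(triisopropylsilyloxy)benzyl chloride
Conditions: SOCl2, pyridine, CH2Cl2, 0 °C
Reagents that add atoms: thionyl chloride, ClS(Cl)=O
Why: Chlorodehydroxylation through the chlorosulfite, buffered with pyridine so that the aryl silyl ether and the electron-rich ring are not exposed to free HCl.

Step 6
Reactants: 7 but-2-yn-1-ol
Product: 8 but-2-ynal
Conditions: activated MnO2 (excess), CH2Cl2, rt; filtered and used as a solution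
Reagents that add atoms: none
Why: MnO2 oxidation of a propargylic alcohol stops at the ynal, and filtration avoids isolating the volatile aldehyde.

Step 7
Reactants: 8 but-2-ynal; 9 propargyl bromide
Product: 11 hepta-1,5-diyn-4-ol (racemic), via allenylzinc bromide 10 (not isolated)
Conditions: 9, Zn dust, THF, 0 °C; then 8, 0 °C → rt; aq. NH4Cl
Reagents that add atoms: none
Why: Zinc Barbier propargylation, in which the allenylzinc species adds through its γ-carbon (SE2′) to give the homopropargylic alcohol and so forms C4–C5.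

Step 8
Reactants: 11 hepta-1,5-diyn-4-ol
Product: 12 tert-butyl(hepta-1,5-diyn-4-yloxy)dimethylsilane
Conditions: TBSCl, imidazole, DMF, rt
Reagents that add atoms: tert-butyldimethylsilyl chloride, CC(C)(C)[Si](C)(C)Cl
Why: Standard silylation of a secondary alcohol, which removes the acidic hydrogen before the organoaluminium step.

Step 9
Reactants: 12 tert-butyl(hepta-1,5-diyn-4-yloxy)dimethylsilane; 6 2-methoxy-3-methyl-5-(triisopropylsilyloxy)benzyl chloride
Product: 14 tert-butyl({(6E)-8-[2-methoxy-3-methyl-5-(triisopropylsilyloxy)phenyl]-6-methyloct-6-en-2-yn-4-yl}oxy)dimethylsilane, via alkenyldimethylalane 13 (not isolated)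
Conditions: AlMe3, Cp2ZrCl2 (cat.), ClCH2CH2Cl, 0 °C → rt; volatiles removed; then 6, NiCl2(PPh3)2/n-BuLi (1:2, cat., gives zerovalent nickel), THF, rt
Reagents that add atoms: trimethylaluminium, C[Al](C)C
Why: The methylzirconium/aluminium species formed from Cp2ZrCl2 and AlMe3 adds methyl and metal syn across the terminal C2≡C3 bond, methyl to the internal carbon C3, to give alkenylalane 13; zerovalent nickel then inserts into the benzylic C–Cl bond of 6, the alkenyl group moves from aluminium to nickel, and reductive elimination forms C1–C2 with the alkene geometry retained. The closest known reaction type is the zirconium-catalysed methylalumination of terminal alkynes (Negishi carboalumination) coupled in the same flask with nickel-catalysed benzylation of the alkenylalane, as established for prenylated arenes and quinone side chains. No ring is closed and no stereocentre is made; the only stereochemical element is the C2=C3 geometry, fixed as E by syn addition followed by stereoretentive coupling. The step needs terminal-over-internal alkyne selectivity and methyl delivery to C3: both are inherent to the zirconium-catalysed addition, and the internal C6≡C7 alkyne is further slowed by its methyl cap and the adjacent silyloxy-bearing carbon. Both hydroxyls are silylated so that no aluminium alkoxide forms, and excess AlMe3 is stripped before the coupling to suppress methyl transfer to the benzyl group.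

Step 10
Reactants: 14 tert-butyl({(6E)-8-[2-methoxy-3-methyl-5-(triisopropylsilyloxy)phenyl]-6-methyloct-6-en-2-yn-4-yl}oxy)dimethylsilane
Product: 15 (6E)-8-[2-methoxy-3-methyl-5-(triisopropylsilyloxy)phenyl]-6-methyloct-6-en-2-yn-4-ol
Conditions: CSA (0.2 equiv), MeOH/CH2Cl2, rt
Reagents that add atoms: none
Why: Acid-catalysed methanolysis should cleave the secondary alkyl silyl ether, while the aryl triisopropylsilyl ether, which is far more stable to acid, stays on.

Step 11
Reactants: 15 (6E)-8-[2-methoxy-3-methyl-5-(triisopropylsilyloxy)phenyl]-6-methyloct-6-en-2-yn-4-ol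
Product: 17 (2Z,6E)-2-iodo-8-[2-methoxy-3-methyl-5-(triisopropylsilyloxy)phenyl]-6-methylocta-2,6-dien-4-ol, via cyclic sodium alkenylaluminate 16 (not isolated)
Conditions: NaAlH2(OCH2CH2OMe)2, THF, 0 °C → rt; then I2, THF, −78 → 0 °C
Reagents that add atoms: iodine, II
Why: Hydroxyl-directed trans-hydroalumination of the propargylic alcohol puts hydride on C6 and aluminium on C7 in a five-membered aluminate, and iodinolysis with retention gives the iodoalkene with iodine cis to the carbinol carbon.

Step 12
Reactants: 18 (S)-2-methylglycidol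
Product: 19 (2R)-2-methylpent-4-ene-1,2-diol
Conditions: CH2=CHMgBr (3 equiv), CuI (10 mol %), THF, −30 → 0 °C
Reagents that add atoms: vinylmagnesium bromide, C=C[Mg]Br
Why: Copper-catalysed Grignard opening of a 2,2-disubstituted epoxide at its CH2 terminus builds the allyl group without touching the quaternary carbon, so the configuration of the future C11 is carried over unchanged.

Step 13
Reactants: 19 (2R)-2-methylpent-4-ene-1,2-diol
Product: 20 (2R)-2-hydroxy-2-methylpent-4-enal
Conditions: (COCl)2, DMSO, CH2Cl2, −78 °C; Et3N, −78 → 0 °C; used crude at once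
Reagents that add atoms: none
Why: Swern oxidation converts the primary hydroxyl to the aldehyde while the tertiary hydroxyl cannot be oxidised, and the fully substituted α-carbon cannot epimerise.

Step 14
Reactants: 20 (2R)-2-hydroxy-2-methylpent-4-enal; 21 2-methylbut-3-yn-2-ol
Product: 23 (6R)-2,6-dimethylnon-8-en-3-yne-2,5,6-triol (C5 epimers), via dilithium alkynolate 22 (not isolated)
Conditions: 21, n-BuLi (2 equiv per 21), THF, −78 → 0 °C; then 20 (0.45 equiv), −78 °C → rt; aq. work-up
Reagents that add atoms: none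
Why: Acetylide addition to the aldehyde forms C12–C13, with one equivalent of the dianion sacrificed to the free hydroxyl of 20, and the new carbinol configuration is irrelevant because C12 ends as a ketone.

Step 15
Reactants: 23 (6R)-2,6-dimethylnon-8-en-3-yne-2,5,6-triol
Product: 24 (6R)-5-(tert-butyldimethylsilyloxy)-2,6-dimethylnon-8-en-3-yne-2,6-diol
Conditions: TBSCl, imidazole, DMF, rt
Reagents that add atoms: tert-butyldimethylsilyl chloride, CC(C)(C)[Si](C)(C)Cl
Why: Chemoselective silylation takes the only secondary hydroxyl in the presence of two tertiary ones, which blocks the C12 oxygen as a competing nucleophile for the ring closure.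

Step 16
Reactants: 24 (6R)-5-(tert-butyldimethylsilyloxy)-2,6-dimethylnon-8-en-3-yne-2,6-diol
Product: 25 (3Z,6R)-5-(tert-butyldimethylsilyloxy)-2,6-dimethylnona-3,8-diene-2,6-diol
Conditions: H2 (1 atm), Pd/CaCO3 (Pb-poisoned, Lindlar), quinoline, EtOAc, rt, stopped at one equivalent of H2
Reagents that add atoms: none
Why: Lindlar semihydrogenation adds hydrogen syn to the alkyne, which binds the poisoned palladium surface more strongly than the terminal alkene, and gives the cis C13=C14 alkene needed for cyclisation.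

Step 17
Reactants: 25 (3Z,6R)-5-(tert-butyldimethylsilyloxy)-2,6-dimethylnona-3,8-diene-2,6-diol
Product: 26 tert-butyl{[(2R)-2,6,6-trimethyl-2-(prop-2-en-1-yl)-3,6-dihydro-2H-pyran-3-yl]oxy}dimethylsilane
Conditions: CSA (10 mol %), 4 Å MS, CH2Cl2, 0 °C → rt
Reagents that add atoms: none
Why: Acid-catalysed cyclodehydration (intramolecular SN1 allylic etherification) in which the tertiary allylic hydroxyl at C15 ionises, the C11 hydroxyl captures the cation at C15 across the cis alkene to close the six-membered ring, no dihydrofuran can form because the C12 oxygen is silylated, and C11 keeps its configuration because its C–O bond is not broken.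

Step 18
Reactants: 26 tert-butyl{[(2R)-2,6,6-trimethyl-2-(prop-2-en-1-yl)-3,6-dihydro-2H-pyran-3-yl]oxy}dimethylsilane
Product: 27 (2R)-2,6,6-trimethyl-2-(prop-2-en-1-yl)-3,6-dihydro-2H-pyran-3-ol
Conditions: TBAF, THF, rt → 40 °C
Reagents that add atoms: none
Why: Fluoride desilylation frees the ring carbinol at the fragment stage, where no aryl silyl ether is present to be lost.

Step 19
Reactants: 27 (2R)-2,6,6-trimethyl-2-(prop-2-en-1-yl)-3,6-dihydro-2H-pyran-3-ol; 17 (2Z,6E)-2-iodo-8-[2-methoxy-3-methyl-5-(triisopropylsilyloxy)phenyl]-6-methylocta-2,6-dien-4-ol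
Product: 29 (2R)-2-{(4Z,8E)-6-hydroxy-10-[2-methoxy-3-methyl-5-(triisopropylsilyloxy)phenyl]-4,8-dimethyldeca-4,8-dien-1-yl}-2,6,6-trimethyl-3,6-dihydro-2H-pyran-3-ol (carbinol epimers), via B-alkyl-9-BBN borane 28 (not isolated)
Conditions: 27 (1.5 equiv), 9-BBN (excess), THF, rt; then 17, Pd(dppf)Cl2 (10 mol %), AsPh3, Cs2CO3, DMF/H2O, rt
Reagents that add atoms: none
Why: B-alkyl Suzuki–Miyaura coupling, in which 9-BBN adds only to the terminal alkene (the ring alkene is cis-disubstituted between two fully substituted carbons) and the alkylborane couples with the iodoalkene with retention to form C7–C8 with the 6Z geometry intact.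

Step 20
Reactants: 29 (2R)-2-{(4Z,8E)-6-hydroxy-10-[2-methoxy-3-methyl-5-(triisopropylsilyloxy)phenyl]-4,8-dimethyldeca-4,8-dien-1-yl}-2,6,6-trimethyl-3,6-dihydro-2H-pyran-3-ol
Product: 30 (2R)-2-{(4Z,8E)-10-[2-methoxy-3-methyl-5-(triisopropylsilyloxy)phenyl]-4,8-dimethyl-6-oxodeca-4,8-dien-1-yl}-2,6,6-trimethyl-2H-pyran-3(6H)-one
Conditions: Dess–Martin periodinane (3 equiv), NaHCO3, CH2Cl2, 0 °C → rt
Reagents that add atoms: none
Why: Buffered Dess–Martin oxidation converts both secondary allylic alcohols to enones under near-neutral conditions that should move neither the skipped C2=C3 alkene nor the Z-enone, and the silylated phenol is inert to the oxidant.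

Step 21
Reactants: 30 (2R)-2-{(4Z,8E)-10-[2-methoxy-3-methyl-5-(triisopropylsilyloxy)phenyl]-4,8-dimethyl-6-oxodeca-4,8-dien-1-yl}-2,6,6-trimethyl-2H-pyran-3(6H)-one
Product: 31 (2R)-2-[(4Z,8E)-10-(5-hydroxy-2-methoxy-3-methylphenyl)-4,8-dimethyl-6-oxodeca-4,8-dien-1-yl]-2,6,6-trimethyl-2H-pyran-3(6H)-one (CNP0160516.2)
Conditions: TBAF, AcOH (1:1), THF, 0 °C
Reagents that add atoms: none
Why: Fluoride cleavage of the aryl silyl ether, buffered with acetic acid so that the phenoxide is protonated at once and the doubly activated C4 methylene and the Z-enone are not exposed to base.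

**Compound list**

1 | 2-methylhydroquinone | Cc1cc(O)ccc1O | starting material
2 | 2-methyl-4-(triisopropylsilyloxy)phenol | Cc1cc(O[Si](C(C)C)(C(C)C)C(C)C)ccc1O | intermediate
3 | 2-hydroxy-3-methyl-5-(triisopropylsilyloxy)benzaldehyde | Cc1cc(O[Si](C(C)C)(C(C)C)C(C)C)cc(C=O)c1O | intermediate
4 | 2-methoxy-3-methyl-5-(triisopropylsilyloxy)benzaldehyde | COc1c(C)cc(O[Si](C(C)C)(C(C)C)C(C)C)cc1C=O | intermediate
5 | [2-methoxy-3-methyl-5-(triisopropylsilyloxy)phenyl]methanol | COc1c(C)cc(O[Si](C(C)C)(C(C)C)C(C)C)cc1CO | intermediate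
6 | 2-methoxy-3-methyl-5-(triisopropylsilyloxy)benzyl chloride | COc1c(C)cc(O[Si](C(C)C)(C(C)C)C(C)C)cc1CCl | intermediate
7 | but-2-yn-1-ol | CC#CCO | starting material
8 | but-2-ynal | CC#CC=O | intermediate
9 | propargyl bromide | C#CCBr | starting material
10 | allenylzinc bromide | C=C=C[Zn]Br | intermediate
11 | hepta-1,5-diyn-4-ol (racemic) | C#CCC(O)C#CC | intermediate
12 | tert-butyl(hepta-1,5-diyn-4-yloxy)dimethylsilane | C#CCC(O[Si](C)(C)C(C)(C)C)C#CC | intermediate
13 | dimethyl[(1E)-2-methyl-4-(tert-butyldimethylsilyloxy)hept-1-en-5-yn-1-yl]alane | C[Al](C)/C=C(\C)CC(O[Si](C)(C)C(C)(C)C)C#CC | intermediate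
14 | tert-butyl({(6E)-8-[2-methoxy-3-methyl-5-(triisopropylsilyloxy)phenyl]-6-methyloct-6-en-2-yn-4-yl}oxy)dimethylsilane | COc1c(C)cc(O[Si](C(C)C)(C(C)C)C(C)C)cc1C/C=C(\C)CC(O[Si](C)(C)C(C)(C)C)C#CC | intermediate
15 | (6E)-8-[2-methoxy-3-methyl-5-(triisopropylsilyloxy)phenyl]-6-methyloct-6-en-2-yn-4-ol | COc1c(C)cc(O[Si](C(C)C)(C(C)C)C(C)C)cc1C/C=C(\C)CC(O)C#CC | intermediate
16 | cyclic sodium alkenylaluminate (five-membered O–Al–C7=C6–C5 ring, two 2-methoxyethoxy groups on aluminium) | [Na+].COCCO[Al-]1(OCCOC)OC(C/C(C)=C/Cc2cc(O[Si](C(C)C)(C(C)C)C(C)C)cc(C)c2OC)C=C1C | intermediate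
17 | (2Z,6E)-2-iodo-8-[2-methoxy-3-methyl-5-(triisopropylsilyloxy)phenyl]-6-methylocta-2,6-dien-4-ol | COc1c(C)cc(O[Si](C(C)C)(C(C)C)C(C)C)cc1C/C=C(\C)CC(O)/C=C(/C)I | intermediate
18 | (S)-2-methylglycidol | C[C@]1(CO)CO1 | starting material
19 | (2R)-2-methylpent-4-ene-1,2-diol | C=CC[C@@](C)(O)CO | intermediate
20 | (2R)-2-hydroxy-2-methylpent-4-enal | C=CC[C@@](C)(O)C=O | intermediate
21 | 2-methylbut-3-yn-2-ol | C#CC(C)(C)O | starting material
22 | dilithium 2-methylbut-3-yn-2-olate acetylide | [Li]C#CC(C)(C)O[Li] | intermediate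
23 | (6R)-2,6-dimethylnon-8-en-3-yne-2,5,6-triol (C5 epimers) | C=CC[C@@](C)(O)C(O)C#CC(C)(C)O | intermediate
24 | (6R)-5-(tert-butyldimethylsilyloxy)-2,6-dimethylnon-8-en-3-yne-2,6-diol | C=CC[C@@](C)(O)C(O[Si](C)(C)C(C)(C)C)C#CC(C)(C)O | intermediate
25 | (3Z,6R)-5-(tert-butyldimethylsilyloxy)-2,6-dimethylnona-3,8-diene-2,6-diol | C=CC[C@@](C)(O)C(O[Si](C)(C)C(C)(C)C)/C=C\C(C)(C)O | intermediate
26 | tert-butyl{[(2R)-2,6,6-trimethyl-2-(prop-2-en-1-yl)-3,6-dihydro-2H-pyran-3-yl]oxy}dimethylsilane | C=CC[C@@]1(C)OC(C)(C)C=CC1O[Si](C)(C)C(C)(C)C | intermediate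
27 | (2R)-2,6,6-trimethyl-2-(prop-2-en-1-yl)-3,6-dihydro-2H-pyran-3-ol | C=CC[C@@]1(C)OC(C)(C)C=CC1O | intermediate
28 | (2R)-2-[3-(9-borabicyclo[3.3.1]nonan-9-yl)propyl]-2,6,6-trimethyl-3,6-dihydro-2H-pyran-3-ol | B1(CCC[C@@]3(C)OC(C)(C)C=CC3O)C2CCCC1CCC2 | intermediate
29 | (2R)-2-{(4Z,8E)-6-hydroxy-10-[2-methoxy-3-methyl-5-(triisopropylsilyloxy)phenyl]-4,8-dimethyldeca-4,8-dien-1-yl}-2,6,6-trimethyl-3,6-dihydro-2H-pyran-3-ol | COc1c(C)cc(O[Si](C(C)C)(C(C)C)C(C)C)cc1C/C=C(\C)CC(O)/C=C(/C)CCC[C@@]1(C)OC(C)(C)C=CC1O | intermediate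
30 | (2R)-2-{(4Z,8E)-10-[2-methoxy-3-methyl-5-(triisopropylsilyloxy)phenyl]-4,8-dimethyl-6-oxodeca-4,8-dien-1-yl}-2,6,6-trimethyl-2H-pyran-3(6H)-one | COc1c(C)cc(O[Si](C(C)C)(C(C)C)C(C)C)cc1C/C=C(\C)CC(=O)/C=C(/C)CCC[C@@]1(C)OC(C)(C)C=CC1=O | intermediate
31 | (2R)-2-[(4Z,8E)-10-(5-hydroxy-2-methoxy-3-methylphenyl)-4,8-dimethyl-6-oxodeca-4,8-dien-1-yl]-2,6,6-trimethyl-2H-pyran-3(6H)-one | COc1c(C)cc(O)cc1C/C=C(\C)CC(=O)/C=C(/C)CCC[C@@]1(C)OC(C)(C)C=CC1=O | target

**Count and risks**

Total step count: 21. Longest linear sequence: 11 steps (steps 1–5, 9, 10, 11, 19, 20, 21).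

Steps most likely to fail:

1. Step 17. The tertiary allyl cation may lose a proton to give a diene, or be recaptured by water with allylic transposition, faster than the hindered tertiary hydroxyl closes the ring. The fallback replaces cation chemistry by π-activation of an allene. It sets out from 20 and returns at 26.
   - Lithiated 3-methoxy-3-methylbut-1-yne (n-BuLi, THF) is added to 20 to give (6R)-2-methoxy-2,6-dimethylnon-8-en-3-yne-5,6-diol F1.
   - LiAlH4 in THF, directed by the C12 alkoxide, delivers hydride to C13 and expels methoxide to give the allenic diol (4R)-4,8-dimethylnona-1,6,7-triene-4,5-diol F2.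
   - TBSCl/imidazole silylates the secondary hydroxyl to give (4R)-5-(tert-butyldimethylsilyloxy)-4,8-dimethylnona-1,6,7-trien-4-ol F3.
   - Ph3PAuCl/AgBF4 (monovalent gold) in CH2Cl2 should then effect the 6-endo cycloisomerisation of this β-hydroxyallene, with the C11 hydroxyl adding to the CMe2 terminus, to give 26.

2. Step 9. Carbometalation may be sluggish next to the silyloxy-bearing carbon, or the nickel stage may suffer protodealumination or methyl transfer, so that the alkenyl–benzyl bond does not form cleanly in one flask. The fallback separates the two events and changes the coupling metals while forming the same two bonds. It sets out from 12 and 6 and returns at 14.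
   - The alkenylalane 13 is quenched with iodine to give tert-butyl{[(6E)-7-iodo-6-methylhept-6-en-2-yn-4-yl]oxy}dimethylsilane F4, which can be purified.
   - Chloride 6 is converted with Zn dust/LiCl in THF into [2-methoxy-3-methyl-5-(triisopropylsilyloxy)benzyl]zinc chloride F5.
   - A Negishi coupling of F4 and F5 with Pd(PPh3)4 (zerovalent palladium) in THF gives 14 with retention of the E geometry.

3. Step 19. Hydroboration may be incomplete because the free ring hydroxyl consumes borane, the alkylpalladium intermediate may undergo β-hydride elimination or protodeboronation, and the aqueous base may erode the aryl silyl ether. The fallback is a base-free Negishi coupling. It sets out from 27 and returns at 29.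
   - TESCl/imidazole gives triethyl{[(2R)-2,6,6-trimethyl-2-(prop-2-en-1-yl)-3,6-dihydro-2H-pyran-3-yl]oxy}silane F6.
   - Hydroboration with dicyclohexylborane followed by iodinolysis (I2, NaOMe) gives {[(2R)-2-(3-iodopropyl)-2,6,6-trimethyl-3,6-dihydro-2H-pyran-3-yl]oxy}triethylsilane F7.
   - Zinc insertion (Zn, LiCl, THF) gives the alkylzinc iodide {3-[(2R)-2,6,6-trimethyl-3-(triethylsilyloxy)-3,6-dihydro-2H-pyran-2-yl]propyl}zinc iodide F8.
   - F8, used in excess, is coupled with 17 under Pd(dppf)Cl2 in THF/DMA to give the triethylsilyl ether of 29, (2Z,6E)-8-[2-methoxy-3-methyl-5-(triisopropylsilyloxy)phenyl]-2,6-dimethyl-10-[(2R)-2,6,6-trimethyl-3-(triethylsilyloxy)-3,6-dihydro-2H-pyran-2-yl]... in short, the 3-O-triethylsilyl ether of 29 F9.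
   - PPTS in MeOH removes the triethylsilyl group, leaves the aryl triisopropylsilyl ether, and gives 29.

**Further compounds**

F1 | step 17 | (6R)-2-methoxy-2,6-dimethylnon-8-en-3-yne-5,6-diol | C=CC[C@@](C)(O)C(O)C#CC(C)(C)OC
F2 | step 17 | (4R)-4,8-dimethylnona-1,6,7-triene-4,5-diol | C=CC[C@@](C)(O)C(O)C=C=C(C)C
F3 | step 17 | (4R)-5-(tert-butyldimethylsilyloxy)-4,8-dimethylnona-1,6,7-trien-4-ol | C=CC[C@@](C)(O)C(O[Si](C)(C)C(C)(C)C)C=C=C(C)C
F4 | step 9 | tert-butyl{[(6E)-7-iodo-6-methylhept-6-en-2-yn-4-yl]oxy}dimethylsilane | I/C=C(\C)CC(O[Si](C)(C)C(C)(C)C)C#CC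
F5 | step 9 | [2-methoxy-3-methyl-5-(triisopropylsilyloxy)benzyl]zinc chloride | COc1c(C)cc(O[Si](C(C)C)(C(C)C)C(C)C)cc1C[Zn]Cl
F6 | step 19 | triethyl{[(2R)-2,6,6-trimethyl-2-(prop-2-en-1-yl)-3,6-dihydro-2H-pyran-3-yl]oxy}silane | C=CC[C@@]1(C)OC(C)(C)C=CC1O[Si](CC)(CC)CC
F7 | step 19 | {[(2R)-2-(3-iodopropyl)-2,6,6-trimethyl-3,6-dihydro-2H-pyran-3-yl]oxy}triethylsilane | ICCC[C@@]1(C)OC(C)(C)C=CC1O[Si](CC)(CC)CC
F8 | step 19 | {3-[(2R)-2,6,6-trimethyl-3-(triethylsilyloxy)-3,6-dihydro-2H-pyran-2-yl]propyl}zinc iodide | I[Zn]CCC[C@@]1(C)OC(C)(C)C=CC1O[Si](CC)(CC)CC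
F9 | step 19 | 3-O-triethylsilyl ether of 29 | COc1c(C)cc(O[Si](C(C)C)(C(C)C)C(C)C)cc1C/C=C(\C)CC(O)/C=C(/C)CCC[C@@]1(C)OC(C)(C)C=CC1O[Si](CC)(CC)CC
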